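**Assumptions**
- "4α" is read as the 3,4-trans (4S) configuration written in the SMILES.
- (+)-Fustin and (+)-mollisacacidin are sold only as mg-scale standards, so both are made here from bulk larch (+)-taxifolin.

## Retrosynthetic overview
1. No ring is built. Rings A/C/B of the upper unit come from (+)-taxifolin **1**, and rings D/F/E of the lower unit come from (+)-catechin **2**. All four C2/C3 stereocentres are bought.
2. The chelated 5-OH of **1** is singled out and removed (tribenzyl ether **3** → 5-triflate **4** → one-pot hydrogenolysis) to give (+)-fustin **5**. NaBH4 then gives (+)-mollisacacidin **6**.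
3. The key disconnection is C4(upper)–C8(lower). UV photodehydration of **6** gives p-quinone methide **7**, which unprotected **2** captures at C8 to give target **8**.
4. The only new stereocentre, C4, is set in that step by the adjacent C3 carbinol through anti attack, giving 3,4-trans.

## Route

**Step 1**
Reactants: **1** (+)-taxifolin, (2R,3R)-2-(3,4-dihydroxyphenyl)-3,5,7-trihydroxychroman-4-one
Product: **3** (2R,3R)-7-benzyloxy-2-[3,4-bis(benzyloxy)phenyl]-3,5-dihydroxychroman-4-one
Conditions: BnBr (3.2 equiv), K2CO3 (3.5 equiv), DMF, 0 °C → rt, Ar, 14 h
Reagents that add atoms: benzyl bromide, BrCc1ccccc1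
Why: Williamson etherification benzylates the acidic 7-, 3'- and 4'-phenols, while the 5-OH (hydrogen-bonded to C4=O) and the aliphatic 3-OH stay free; C2/C3 are untouched because room temperature, argon and fast capping of the 4'-OH suppress the ring-opening that epimerises C2.

**Step 2**
Reactants: **3**
Product: **4** (2R,3R)-7-benzyloxy-2-[3,4-bis(benzyloxy)phenyl]-3-hydroxy-4-oxochroman-5-yl trifluoromethanesulfonate
Conditions: PhNTf2 (1.3 equiv), Et3N (2 equiv), DMAP (10 mol %), CH2Cl2, 0 °C → rt, Ar
Reagents that add atoms: N-phenylbis(trifluoromethanesulfonimide), O=S(=O)(N(c1ccccc1)S(=O)(=O)C(F)(F)F)C(F)(F)F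
Why: Phenol-selective triflyl transfer reacts only with the one remaining phenoxide, since PhNTf2 does not sulfonylate the secondary 3-OH, and the mild amine base leaves the α-ketol stereocentres intact.

**Step 3**
Reactants: **4**
Product: **5** (+)-fustin, (2R,3R)-2-(3,4-dihydroxyphenyl)-3,7-dihydroxychroman-4-one
Conditions: H2 (1 atm), 10% Pd/C, Et3N (1.5 equiv), EtOAc–MeOH, rt; then AcOH, filter, crystallise from water
Reagents that add atoms: none
Why: Heterogeneous Pd hydrogenolysis reduces the electron-poor ortho-acyl aryl triflate (C5–OTf → C5–H, amine as TfOH scavenger) and cleaves the three aryl benzyl ethers in the same flask, while the electron-rich aryl ketone and the C2–O1 bond survive at 1 atm in non-acidic medium and C2/C3 are retained.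

**Step 4**
Reactants: **5**
Product: **6** (+)-mollisacacidin, (2R,3S,4R)-2-(3,4-dihydroxyphenyl)chroman-3,4,7-triol (2,3-trans-3,4-trans)
Conditions: NaBH4 (5 equiv), EtOH, 0 °C → rt; AcOH to pH 6, EtOAc extraction, no strong acid
Reagents that add atoms: none
Why: Substrate-controlled borohydride reduction adds hydride axially to the half-chair with equatorial 2-aryl and 3-OH, giving mainly the equatorial 4-OH; any 4-epimer is carried forward because C4 becomes planar in Step 5.

**Step 5 (key step)**
Reactants: **6** (+)-mollisacacidin (1 equiv, 20 mM); **2** (+)-catechin, (2R,3S)-2-(3,4-dihydroxyphenyl)chroman-3,5,7-triol (5 equiv, 0.1 M)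
Product: **8** fisetinidol-(4α,8)-catechin, (2R,3S,4S)-2-(3,4-dihydroxyphenyl)-4-[(2R,3S)-2-(3,4-dihydroxyphenyl)-3,5,7-trihydroxychroman-8-yl]chroman-3,7-diol, formed via transient **7**, (2R,3S)-2-(3,4-dihydroxyphenyl)-3-hydroxy-2,3-dihydro-7H-chromen-7-one (not isolated)
Conditions: hν (295–300 nm, FEP-coil flow reactor, about 10 min residence), degassed MeCN–20 mM phosphate buffer pH 7 (1:1), 5 °C, Ar, stopped at about 75% conversion of **6**; Sephadex LH-20 (EtOH), then prep RP-HPLC; **2** and **6** recovered
Reagents that add atoms: none
Why: Proposed new method: exciting the 7-hydroxychroman chromophore of **6** makes the 7-OH strongly acidic, so water-mediated excited-state proton loss coupled with expulsion of the para-benzylic 4-OH (formal photodehydration) gives the neutral p-quinone methide **7** at pH 7, where **6** is thermally inert; C8, the most nucleophilic carbon of **2** (helped by the small A-ring phenolate fraction), then adds in 1,6-fashion and the ring rearomatises to form the C4–C8 bond; capture of **7** by water only regenerates **6** or its 4-epimer (both photoactive), and O-alkylation by phenols is reversible, so material funnels to the C–C product; C4 is set by C3, because the bulky flavanyl nucleophile approaches the half-chair of **7** anti to the 3-OH (3,4-trans, 4S), and the neutral quinone methide should be more selective than the protonated cation of the acid process (projected 4α:4β about 3:1 and C8:C6 about 5:1, unverified); the closest known chemistry is photodehydration of hydroxybenzyl alcohols to quinone methides trapped by O-, N- and S-nucleophiles, plus thermal acid- or base-generated flavan-4-yl electrophile couplings, whereas use on a flavan-3,4-diol with an arene C-nucleophile to make an interflavan bond is new.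

## Compound list
| No. | Name | SMILES | Role |
|---|---|---|---|
| 1 | (+)-taxifolin (2R,3R) | Oc1cc(O)c2c(c1)O[C@H](c1ccc(O)c(O)c1)[C@@H](O)C2=O | starting material |
| 2 | (+)-catechin (2R,3S) | Oc1cc(O)c2c(c1)O[C@H](c1ccc(O)c(O)c1)[C@@H](O)C2 | starting material |
| 3 | 7,3',4'-tri-O-benzyltaxifolin (2R,3R) | c1ccccc1COc1cc(O)c2c(c1)O[C@H](c1ccc(OCc3ccccc3)c(OCc3ccccc3)c1)[C@@H](O)C2=O | intermediate |
| 4 | 7,3',4'-tri-O-benzyltaxifolin 5-O-triflate (2R,3R) | c1ccccc1COc1cc(OS(=O)(=O)C(F)(F)F)c2c(c1)O[C@H](c1ccc(OCc3ccccc3)c(OCc3ccccc3)c1)[C@@H](O)C2=O | intermediate |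
| 5 | (+)-fustin (2R,3R) | Oc1ccc2c(c1)O[C@H](c1ccc(O)c(O)c1)[C@@H](O)C2=O | intermediate |
| 6 | (+)-mollisacacidin (2R,3S,4R) | Oc1ccc2c(c1)O[C@H](c1ccc(O)c(O)c1)[C@@H](O)[C@@H]2O | intermediate |
| 7 | fisetinidol A-ring p-quinone methide (2R,3S) | O=C1C=CC2=C[C@H](O)[C@@H](c3ccc(O)c(O)c3)OC2=C1 | intermediate (transient, not isolated) |
| 8 | fisetinidol-(4α,8)-catechin (2R,3S,4S; 2R,3S) | Oc1ccc2c(c1)O[C@H](c1ccc(O)c(O)c1)[C@@H](O)[C@@H]2c1c(O)cc(O)c2c1O[C@H](c1ccc(O)c(O)c1)[C@@H](O)C2 | target |

## Totals
- Total steps: 5
- Longest linear sequence: 5 (**1** → **3** → **4** → **5** → **6** → **8**); **2** is used as purchased.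

## Three steps most likely to fail

1. **Step 5 (proposed new photocoupling).**
   - Excess **2** absorbs most of the light (inner filter).
   - The known O1–C2 photo-ring-opening leaks material into 2,3-cis isomers. This should be limited, because reclosure is governed by C3 and favours 2,3-trans, but it is real.
   - 4β,8- and 4α,6-linked isomers and trimers will also form.
   - Fallback (known chemistry): drop the light and ionise **6** thermally. The biomimetic condensation of **6** with excess **2** in 0.1 M aqueous HCl at rt gives **8** together with its 4β,8 and 4α,6 isomers, which are separated on Sephadex LH-20.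

2. **Step 3 (simultaneous detriflation and tris-debenzylation).**
   - The amine may slow O-benzyl cleavage.
   - The triflate may undergo S–O solvolysis back to the 5-OH.
   - The ketone may over-reduce, or the ring may open.
   - Fallback: separate the two events. First reduce the triflate in **4** by homogeneous Pd(0) hydride transfer (Pd(OAc)2/dppf, HCO2H–Et3N, DMF, 70 °C) to tri-O-benzylfustin, then debenzylate under neutral H2/Pd(OH)2–C. This costs one extra step.

3. **Step 1 (selective tribenzylation).**
   - Di- and tetra-benzyl mixtures may form.
   - Carbonate may erode C2/C3 or promote air oxidation to the flavonol.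
   - Fallback: replace base-mediated alkylation with imidazole-mediated silylation (TBSCl, imidazole, DMF). The chelated 5-OH stays free, and silylation of the 3-OH is harmless. Then triflate, reduce with Pd/formate and desilylate with Et3N·3HF to reach **5**. This costs one extra step.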